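**Retrosynthetic overview**
1. Endgame from a C3=C4 olefin: trans-diaxial AcOH opening of the 3β,4β-epoxide gives C3–OH/C4–OAc; the olefin and C5–H come from a reductive 1,3-transposition of a C3 allylic alcohol; C16 methylenation and C6 oxidation come last.
2. Key disconnection C10–C20: the δ-lactone C8–C7(=O)–O–C20–C10–C9 is closed by para-C-alkylation of a phenoxide by its own iodomethyl ester, so ring A enters as a flat 2,3,4-trisubstituted phenol and leaves as a spiro-cyclohexadienone.
3. Feature that allows this: in six-membered ring A the spiro carbon C10 is para to the C3 oxygen, and C10 sits on C9 cis-vicinal to the C7 carboxyl on C8 of ring C, so O–CH2 reaches C10 through a six-membered transition state; the ortho CH2O group (C6 on C5) fixes the aryl rotamer and thus C10.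
4. Bicyclo[3.2.1]octane: 6-exo radical closure of C12 onto C13 of a cyclopentenone; C8/C9 by an enantioselective chair Claisen rearrangement of a (Z)-3-arylallyl enol ether of methyl 2-oxocyclopentanecarboxylate.
5. Ring order: D (bought) → C (step 11) → lactone with dearomatised ring A (step 14) → ring A functionalised (steps 15–22).

Key step: step 14

Remark: atom numbers are ent-kaurane numbers of the target (ring A = C1–C5 and C10; C6 = aldehyde carbon; C7 = lactone carbonyl; C20 = lactone CH2; C15 = ketone; C16=C17 = methylene); α is the face of ring A that carries C20; Ar = 3-methyl-4-(triisopropylsilyloxy)-2-[(triisopropylsilyloxy)methyl]phenyl.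

**Route**

Step 1
Reactants: 1 methyl 3-hydroxy-2-methylbenzoate
Product: 2 methyl 3-hydroxy-6-iodo-2-methylbenzoate
Conditions: NIS (1.05 equiv), TsOH (10 mol %), MeCN, 0 °C → rt
Reagents that add atoms: N-iodosuccinimide, O=C1CCC(=O)N1I
Why: Electrophilic aromatic iodination should go para to the free hydroxyl, as halogenation of 3-oxygenated benzoates and benzaldehydes does.

Step 2
Reactants: 2 methyl 3-hydroxy-6-iodo-2-methylbenzoate
Product: 3 3-(hydroxymethyl)-4-iodo-2-methylphenol
Conditions: DIBAL-H (3.5 equiv), CH2Cl2, −78 → 0 °C; Rochelle salt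
Reagents that add atoms: none
Why: DIBAL-H reduction of the benzoate to the benzylic alcohol should leave the aryl iodide untouched at low temperature.

Step 3
Reactants: 3 3-(hydroxymethyl)-4-iodo-2-methylphenol
Product: 4 Ar–I, 1-iodo-3-methyl-4-(triisopropylsilyloxy)-2-[(triisopropylsilyloxy)methyl]benzene
Conditions: TIPSCl (2.4 equiv), imidazole (5 equiv), DMF, 40 °C
Reagents that add atoms: chlorotriisopropylsilane, CC(C)[Si](Cl)(C(C)C)C(C)C
Why: Imidazole-mediated silylation protects both hydroxyls in one operation, and the aryl silyl ether stays far more fluoride-labile than the alkyl one, which step 14 uses.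

Step 4
Reactants: 4 Ar–I; 5 prop-2-yn-1-ol
Product: 6 3-Ar-prop-2-yn-1-ol
Conditions: PdCl2(PPh3)2 (3 mol %), CuI (5 mol %), Et3N/THF, 45 °C
Reagents that add atoms: none
Why: Sonogashira coupling of an aryl iodide with a terminal alkyne tolerates the ortho substituent and both silyl ethers.

Step 5
Reactants: 6 3-Ar-prop-2-yn-1-ol
Product: 7 (2Z)-3-Ar-prop-2-en-1-ol
Conditions: H2 (1 atm), Lindlar catalyst, quinoline, EtOAc, rt
Reagents that add atoms: none
Why: Lindlar semihydrogenation adds H2 syn and should give the (Z)-alkene whose geometry later fixes the C8/C9 relative configuration.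

Step 6
Reactants: 7 (2Z)-3-Ar-prop-2-en-1-ol; 8 methyl 2-oxocyclopentane-1-carboxylate
Product: 9 methyl 2-{[(2Z)-3-Ar-prop-2-en-1-yl]oxy}cyclopent-1-ene-1-carboxylate
Conditions: PPh3, DIAD, toluene, 0 °C → rt
Reagents that add atoms: none
Why: Mitsunobu alkylation of the acidic, enolised cyclic β-keto ester should take place at the enol oxygen with SN2 displacement at the primary allylic carbon, leaving the (Z)-alkene intact.

Step 7
Reactants: 9 methyl 2-{[(2Z)-3-Ar-prop-2-en-1-yl]oxy}cyclopent-1-ene-1-carboxylate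
Product: 10 methyl (1S)-1-[(1S)-1-Ar-prop-2-en-1-yl]-2-oxocyclopentane-1-carboxylate
Conditions: C2-symmetric trans-1,2-diaminocyclohexane-derived bis(pyrrolyl)guanidinium BArF4 catalyst (20 mol %, the antipode that gives (S,S)-10), hexanes, 40 °C
Reagents that add atoms: none
Why: Hydrogen-bond-donor-catalysed enantioselective Claisen rearrangement of an O-allyl β-keto ester through a chair transition state, with the (Z)-aryl group axial and the ring CH2 equatorial, should set quaternary C8 and benzylic C9 in the required relative configuration, the catalyst setting the absolute sense.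

Step 8
Reactants: 10 methyl (1S)-1-[(1S)-1-Ar-prop-2-en-1-yl]-2-oxocyclopentane-1-carboxylate
Product: 12 methyl (1S)-1-[(1S)-1-Ar-3-hydroxypropyl]-2-oxocyclopentane-1-carboxylate, via pinacol boronate 11 (not isolated)
Conditions: HBpin (1.3 equiv), [Ir(cod)Cl]2 (2 mol %), dppe (4 mol %), CH2Cl2, rt; then NaBO3·4H2O, THF/H2O, rt
Reagents that add atoms: sodium perborate, [Na+].[O-]OB=O
Why: Iridium-catalysed anti-Markovnikov hydroboration is chemoselective for the terminal alkene over the ketone, and the mildly basic perborate oxidation avoids retro-Claisen opening of the quaternary β-keto ester.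

Step 9
Reactants: 12 methyl (1S)-1-[(1S)-1-Ar-3-hydroxypropyl]-2-oxocyclopentane-1-carboxylate
Product: 14 methyl (1S)-1-[(1S)-1-Ar-3-hydroxypropyl]-2-oxocyclopent-3-ene-1-carboxylate, via bis-silyl enol ether 13 (not isolated)
Conditions: LDA (2.3 equiv), TMSCl (2.6 equiv), THF, −78 °C; then Pd(OAc)2 (1.1 equiv), MeCN, rt; 1 M citric acid work-up
Reagents that add atoms: none
Why: Saegusa–Ito dehydrogenation can only proceed toward C16/C13 because the other α-carbon (C8) is quaternary, and the transient O-TMS ether is lost on work-up.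

Step 10
Reactants: 14 methyl (1S)-1-[(1S)-1-Ar-3-hydroxypropyl]-2-oxocyclopent-3-ene-1-carboxylate
Product: 15 methyl (1S)-1-[(1S)-1-Ar-3-iodopropyl]-2-oxocyclopent-3-ene-1-carboxylate
Conditions: I2, PPh3, imidazole, CH2Cl2, 0 °C
Reagents that add atoms: iodine, II
Why: Appel iodination of the primary alcohol is neutral and is done after enone formation so that no enolate ever meets the alkyl iodide.

Step 11
Reactants: 15 methyl (1S)-1-[(1S)-1-Ar-3-iodopropyl]-2-oxocyclopent-3-ene-1-carboxylate
Product: 16 methyl (1S,2S,5R)-2-Ar-7-oxobicyclo[3.2.1]octane-1-carboxylate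
Conditions: Bu3SnH (1.3 equiv, syringe pump), AIBN (0.1 equiv), benzene, 80 °C, 5 mM
Reagents that add atoms: none
Why: Giese-type 6-exo-trig cyclisation of the nucleophilic primary radical (C12) onto the enone β-carbon (C13) closes ring C, and since the chain can only bridge the face of the five-membered ring that carries it, the new bridgehead C13 is fixed by C8 and the aryl group ends anti to the two-carbon bridge.

Step 12
Reactants: 16 methyl (1S,2S,5R)-2-Ar-7-oxobicyclo[3.2.1]octane-1-carboxylate
Product: 17 (1S,2S,5R)-2-Ar-7-oxobicyclo[3.2.1]octane-1-carboxylic acid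
Conditions: LiI (6 equiv), EtOAc, reflux, dark; then 1 M HCl
Reagents that add atoms: none
Why: SN2 demethylation by iodide at the methyl group bypasses the hindered acyl carbon, and the β-keto acid should not decarboxylate because its enol would be a bridgehead olefin.

Step 13
Reactants: 17 (1S,2S,5R)-2-Ar-7-oxobicyclo[3.2.1]octane-1-carboxylic acid
Product: 18 chloromethyl (1S,2S,5R)-2-Ar-7-oxobicyclo[3.2.1]octane-1-carboxylate
Conditions: ClCH2OSO2Cl (1.3 equiv), n-Bu4NHSO4 (0.1 equiv), NaHCO3 (4 equiv), CH2Cl2/H2O, rt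
Reagents that add atoms: chloromethyl chlorosulfate, ClCOS(=O)(=O)Cl
Why: Phase-transfer O-alkylation of a carboxylate by chloromethyl chlorosulfate is the standard synthesis of acyloxymethyl chlorides and works for pivalate-like hindered acids.

Step 14
Reactants: 18 chloromethyl (1S,2S,5R)-2-Ar-7-oxobicyclo[3.2.1]octane-1-carboxylate
Product: 21 spiro-dienone 7,20-lactone (ring A = 4-methyl-5-[(triisopropylsilyloxy)methyl]cyclohexa-1,4-dien-3-one spiro-fused at C10; C8, C9, C13 as in 16), via caesium phenoxide chloromethyl ester 19 (not isolated), via caesium phenoxide iodomethyl ester 20 (not isolated)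
Conditions: CsF (1.5 equiv), DMF, 0 °C; then dilution with t-BuOH to 2 mM, NaI (3 equiv), 50 °C
Reagents that add atoms: none
Why: Proposed new method: fluoride removes the aryl silyl group and iodide exchanges the chloride, so a phenoxide carrying an iodomethyl ester (a very reactive SN2 electrophile of the pivaloyloxymethyl iodide type) is formed, whose para carbon C10 attacks C20 with loss of iodide while the ring dearomatises to the cross-conjugated dienone. The closest known reaction types are the base- or fluoride-triggered intramolecular para-alkylative dearomatisation of phenols by tethered alkyl halides or sulfonates (Ar1-6 participation) and the C-alkylation of enolates by acyloxymethyl iodides; new is their combination to close a lactone through an ester tether. The δ-lactone closes in 6-exo-tet mode by ipso attack of the arene, which needs the s-cis ester rotamer and is helped by the rigid cis arrangement of C7 and the aryl group on the bicycle. The only new stereocentre, spiro carbon C10, is controlled by C9: the aryl plane should turn its substituted ortho carbon (C5 with CH2OTIPS) toward the C9–H side and away from quaternary C8, and C20 arrives from the C8 face. The step needs C- over O-alkylation and para over other positions: the phenoxide oxygen and the ortho carbons cannot reach C20 within the molecule, the hindered bridgehead carbonyl resists acyl transfer, and high dilution with a hydrogen-bonding cosolvent should hold back intermolecular O-alkylation.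

Step 15
Reactants: 21 spiro-dienone 7,20-lactone
Product: 22 1,2-dihydro enone (ring A = 4-methyl-5-[(triisopropylsilyloxy)methyl]cyclohex-4-en-3-one)
Conditions: H2 (1 atm), RhCl(PPh3)3 (10 mol %), benzene/EtOH, rt
Reagents that add atoms: none
Why: Wilkinson hydrogenation reduces the disubstituted C1=C2 bond of a cross-conjugated dienone and leaves the tetrasubstituted C4=C5 bond, as with steroidal 1,4-dien-3-ones.

Step 16
Reactants: 22 1,2-dihydro enone
Product: 23 (3R)-allylic alcohol (3α-OH, cis to C20)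
Conditions: (S)-Me-CBS (0.5 equiv), catecholborane (1.5 equiv), toluene, −78 °C
Reagents that add atoms: none
Why: Corey–Bakshi–Shibata reduction sets C3 under reagent control (α-substituted alkenyl side as the large group), and at −78 °C the conjugated ketone should react well before the hindered C15 ketone.

Step 17
Reactants: 23 (3R)-allylic alcohol
Product: 26 Δ3-olefin (C3=C4–Me, 5β-H, 5α-CH2OTIPS), via Mitsunobu hydrazone adduct 24 (not isolated), via allylic diazene 25 (not isolated)
Conditions: IPNBSH, PPh3, DEAD, THF, 0 °C → rt; then CF3CH2OH/H2O (1:1), rt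
Reagents that add atoms: none
Why: Myers reductive 1,3-transposition: Mitsunobu displacement inverts C3, loss of sulfinate gives the 3β-diazene, and its retro-ene loss of N2 delivers hydrogen suprafacially to the β face of C5, setting C5 and moving the double bond to C3=C4.

Step 18
Reactants: 26 Δ3-olefin
Product: 27 3β,4β-epoxide
Conditions: m-CPBA (1.2 equiv), NaHCO3, CH2Cl2, 0 °C
Reagents that add atoms: 3-chloroperbenzoic acid, OOC(=O)c1cccc(Cl)c1
Why: Prilezhaev epoxidation of the only electron-rich alkene should occur anti to the axial C20 methylene on C10 (1,3 to C4) and to the α-CH2OTIPS group, as with 5α-steroidal Δ3-olefins.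

Step 19
Reactants: 27 3β,4β-epoxide
Product: 28 3β-hydroxy-4α-acetoxy-4β-methyl compound (C6–OTIPS, C15 ketone)
Conditions: glacial AcOH, 40 °C
Reagents that add atoms: acetic acid, CC(=O)O
Why: Acid-mediated trans-diaxial (Fürst–Plattner) opening at the tertiary carbon C4 with inversion gives the tertiary acetate and the free secondary alcohol directly, and their diaxial arrangement rules out acyl migration.

Step 20
Reactants: 28 3β-hydroxy-4α-acetoxy-4β-methyl compound
Product: 29 16-methylene-15-ketone (C16=C17 installed)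
Conditions: (CH2O)n (6 equiv), N-methylanilinium trifluoroacetate (3 equiv), THF, reflux
Reagents that add atoms: formaldehyde (from paraformaldehyde), C=O
Why: Gras α-methylenation (Mannich condensation then amine elimination) under weakly acidic conditions can only engage C16, the sole enolisable position of the C15 ketone, and spares acetate, lactone and silyl ether.

Step 21
Reactants: 29 16-methylene-15-ketone
Product: 30 C6 primary alcohol
Conditions: HF·pyridine, pyridine/THF, 0 °C → rt
Reagents that add atoms: none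
Why: Buffered fluoride desilylation removes the primary TIPS ether without base, so the enone and the acetate survive.

Step 22
Reactants: 30 C6 primary alcohol
Product: 31 CNP0199571.1
Conditions: TEMPO (0.2 equiv), PhI(OAc)2 (1.3 equiv), CH2Cl2, rt
Reagents that add atoms: none
Why: TEMPO/PhI(OAc)2 oxidation is selective for the primary alcohol over the hindered axial C3 carbinol and is base-free, so the β-acetoxy aldehyde should neither eliminate nor epimerise at C5.

**Compound list**
1 | methyl 3-hydroxy-2-methylbenzoate | COC(=O)c1cccc(O)c1C | starting material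
2 | methyl 3-hydroxy-6-iodo-2-methylbenzoate | COC(=O)c1c(I)ccc(O)c1C | intermediate
3 | 3-(hydroxymethyl)-4-iodo-2-methylphenol | OCc1c(I)ccc(O)c1C | intermediate
4 | Ar–I, 1-iodo-3-methyl-4-(triisopropylsilyloxy)-2-[(triisopropylsilyloxy)methyl]benzene | CC(C)[Si](C(C)C)(C(C)C)OCc1c(I)ccc(O[Si](C(C)C)(C(C)C)C(C)C)c1C | intermediate
5 | prop-2-yn-1-ol | OCC#C | starting material
6 | 3-Ar-prop-2-yn-1-ol | OCC#Cc1ccc(O[Si](C(C)C)(C(C)C)C(C)C)c(C)c1CO[Si](C(C)C)(C(C)C)C(C)C | intermediate
7 | (2Z)-3-Ar-prop-2-en-1-ol | OC/C=C\c1ccc(O[Si](C(C)C)(C(C)C)C(C)C)c(C)c1CO[Si](C(C)C)(C(C)C)C(C)C | intermediate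
8 | methyl 2-oxocyclopentane-1-carboxylate | COC(=O)C1CCCC1=O | starting material
9 | methyl 2-{[(2Z)-3-Ar-prop-2-en-1-yl]oxy}cyclopent-1-ene-1-carboxylate | COC(=O)C1=C(OC/C=C\c2ccc(O[Si](C(C)C)(C(C)C)C(C)C)c(C)c2CO[Si](C(C)C)(C(C)C)C(C)C)CCC1 | intermediate
10 | methyl (1S)-1-[(1S)-1-Ar-prop-2-en-1-yl]-2-oxocyclopentane-1-carboxylate | O=C1CCC[C@]1(C(=O)OC)[C@@H](C=C)c1ccc(O[Si](C(C)C)(C(C)C)C(C)C)c(C)c1CO[Si](C(C)C)(C(C)C)C(C)C | intermediate
11 | pinacol boronate, methyl (1S)-1-[(1S)-1-Ar-3-(pinacolboryl)propyl]-2-oxocyclopentane-1-carboxylate | O=C1CCC[C@]1(C(=O)OC)[C@@H](CCB1OC(C)(C)C(C)(C)O1)c1ccc(O[Si](C(C)C)(C(C)C)C(C)C)c(C)c1CO[Si](C(C)C)(C(C)C)C(C)C | intermediate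
12 | methyl (1S)-1-[(1S)-1-Ar-3-hydroxypropyl]-2-oxocyclopentane-1-carboxylate | O=C1CCC[C@]1(C(=O)OC)[C@@H](CCO)c1ccc(O[Si](C(C)C)(C(C)C)C(C)C)c(C)c1CO[Si](C(C)C)(C(C)C)C(C)C | intermediate
13 | bis-silyl enol ether, methyl (1S)-1-[(1S)-1-Ar-3-(trimethylsilyloxy)propyl]-2-(trimethylsilyloxy)cyclopent-2-ene-1-carboxylate | C[Si](C)(C)OC1=CCC[C@]1(C(=O)OC)[C@@H](CCO[Si](C)(C)C)c1ccc(O[Si](C(C)C)(C(C)C)C(C)C)c(C)c1CO[Si](C(C)C)(C(C)C)C(C)C | intermediate
14 | methyl (1S)-1-[(1S)-1-Ar-3-hydroxypropyl]-2-oxocyclopent-3-ene-1-carboxylate | O=C1C=CC[C@]1(C(=O)OC)[C@@H](CCO)c1ccc(O[Si](C(C)C)(C(C)C)C(C)C)c(C)c1CO[Si](C(C)C)(C(C)C)C(C)C | intermediate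
15 | methyl (1S)-1-[(1S)-1-Ar-3-iodopropyl]-2-oxocyclopent-3-ene-1-carboxylate | O=C1C=CC[C@]1(C(=O)OC)[C@@H](CCI)c1ccc(O[Si](C(C)C)(C(C)C)C(C)C)c(C)c1CO[Si](C(C)C)(C(C)C)C(C)C | intermediate
16 | methyl (1S,2S,5R)-2-Ar-7-oxobicyclo[3.2.1]octane-1-carboxylate | C1C(=O)[C@]2(C(=O)OC)C[C@H]1CC[C@H]2c1ccc(O[Si](C(C)C)(C(C)C)C(C)C)c(C)c1CO[Si](C(C)C)(C(C)C)C(C)C | intermediate
17 | (1S,2S,5R)-2-Ar-7-oxobicyclo[3.2.1]octane-1-carboxylic acid | C1C(=O)[C@]2(C(=O)O)C[C@H]1CC[C@H]2c1ccc(O[Si](C(C)C)(C(C)C)C(C)C)c(C)c1CO[Si](C(C)C)(C(C)C)C(C)C | intermediate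
18 | chloromethyl (1S,2S,5R)-2-Ar-7-oxobicyclo[3.2.1]octane-1-carboxylate | C1C(=O)[C@]2(C(=O)OCCl)C[C@H]1CC[C@H]2c1ccc(O[Si](C(C)C)(C(C)C)C(C)C)c(C)c1CO[Si](C(C)C)(C(C)C)C(C)C | intermediate
19 | caesium phenoxide chloromethyl ester (18 without the aryl silyl group) | C1C(=O)[C@]2(C(=O)OCCl)C[C@H]1CC[C@H]2c1ccc([O-])c(C)c1CO[Si](C(C)C)(C(C)C)C(C)C.[Cs+] | intermediate
20 | caesium phenoxide iodomethyl ester | C1C(=O)[C@]2(C(=O)OCI)C[C@H]1CC[C@H]2c1ccc([O-])c(C)c1CO[Si](C(C)C)(C(C)C)C(C)C.[Cs+] | intermediate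
21 | spiro-dienone 7,20-lactone (ring A = 4-methyl-5-[(triisopropylsilyloxy)methyl]cyclohexa-1,4-dien-3-one, C10 spiro as in the target) | C1C(=O)[C@]23C[C@H]1CC[C@H]2[C@@]1(C=CC(=O)C(C)=C1CO[Si](C(C)C)(C(C)C)C(C)C)COC3=O | intermediate
22 | 1,2-dihydro enone (C3 ketone, C4=C5) | C1C(=O)[C@]23C[C@H]1CC[C@H]2[C@@]1(CCC(=O)C(C)=C1CO[Si](C(C)C)(C(C)C)C(C)C)COC3=O | intermediate
23 | (3R)-allylic alcohol (3α-OH) | C1C(=O)[C@]23C[C@H]1CC[C@H]2[C@@]1(CC[C@@H](O)C(C)=C1CO[Si](C(C)C)(C(C)C)C(C)C)COC3=O | intermediate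
24 | Mitsunobu hydrazone adduct (3β-N(2-nitrobenzenesulfonyl)-N=CMe2) | C1C(=O)[C@]23C[C@H]1CC[C@H]2[C@@]1(CC[C@H](N(N=C(C)C)S(=O)(=O)c2ccccc2[N+](=O)[O-])C(C)=C1CO[Si](C(C)C)(C(C)C)C(C)C)COC3=O | intermediate
25 | 3β-allylic diazene | C1C(=O)[C@]23C[C@H]1CC[C@H]2[C@@]1(CC[C@H](N=N)C(C)=C1CO[Si](C(C)C)(C(C)C)C(C)C)COC3=O | intermediate
26 | Δ3-olefin (C3=C4–Me, 5β-H, 5α-CH2OTIPS) | C1C(=O)[C@]23C[C@H]1CC[C@H]2[C@@]1(CCC=C(C)[C@H]1CO[Si](C(C)C)(C(C)C)C(C)C)COC3=O | intermediate
27 | 3β,4β-epoxide | C1C(=O)[C@]23C[C@H]1CC[C@H]2[C@@]1(CC[C@@H]2O[C@]2(C)[C@H]1CO[Si](C(C)C)(C(C)C)C(C)C)COC3=O | intermediate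
28 | 3β-hydroxy-4α-acetoxy-4β-methyl compound (C6–OTIPS, C15 ketone) | C1C(=O)[C@]23C[C@H]1CC[C@H]2[C@@]1(CC[C@H](O)[C@@](C)(OC(C)=O)[C@H]1CO[Si](C(C)C)(C(C)C)C(C)C)COC3=O | intermediate
29 | 16-methylene-15-ketone (C6–OTIPS) | C=C1C(=O)[C@]23C[C@H]1CC[C@H]2[C@@]1(CC[C@H](O)[C@@](C)(OC(C)=O)[C@H]1CO[Si](C(C)C)(C(C)C)C(C)C)COC3=O | intermediate
30 | C6 primary alcohol | C=C1C(=O)[C@]23C[C@H]1CC[C@H]2[C@@]1(CC[C@H](O)[C@@](C)(OC(C)=O)[C@H]1CO)COC3=O | intermediate
31 | CNP0199571.1 | C=C1C(=O)[C@]23C[C@H]1CC[C@H]2[C@@]1(CC[C@H](O)[C@@](C)(OC(C)=O)[C@H]1C=O)COC3=O | target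

**Step count**
Total steps: 22. Longest linear sequence: 22 steps (1 → 31); 5 and 8 are bought.

**Steps most likely to fail**

Step 14 (Proposed new method). The ring closure must pass through the disfavoured s-cis ester rotamer, so intermolecular O-alkylation of the phenoxide (oligomerisation) or fluoride capture of the halomethyl ester may outrun it. The fallback uses known chemistry; it sets out from 17 and comes back at 21. Acid 17 is turned with oxalyl chloride into the acid chloride F1 and with diazomethane into the diazoketone F2. Trifluoroacetic acid at −20 °C then triggers the acid-promoted intramolecular alkylation of the para carbon by the protonated diazoketone (the spiroannulation of 3-arylpropionyl diazomethanes, here with loss of the aryl silyl group). This gives the spiro[4.5]dienone diketone F3, in which C10–C20 already exists and the same rotamer preference applies. Buffered Baeyer–Villiger oxidation should then insert oxygen between C7 and C20, because the other candidate, C8, is an acyl-substituted bridgehead of low migratory aptitude, and this gives 21.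

Step 7. Slow turnover of the hindered (Z)-configured ether, a boat-type pathway or the uncatalysed background rearrangement may erode enantio- and diastereocontrol. The fallback sets out from 6 and comes back at 10. Red-Al reduction of 6 gives the (E)-allylic alcohol F4, methyl chloroformate/pyridine gives the methyl carbonate F5, and 8 is allylated with F5 under iridium/phosphoramidite catalysis (branched-selective, diastereo- and enantioselective allylic alkylation of cyclic β-keto esters). Ligand antipode and enolate counter-ion are chosen for the (S,S) isomer; the sense of diastereoselection for this substrate would have to be confirmed.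

Step 19. Acid may induce elimination to an allylic alcohol or a 1,2-hydride shift at the tertiary epoxide carbon instead of acetate capture. The fallback sets out from 26 and comes back at 28. A Prévost reaction (I2, AgOAc, dry AcOH) forms the iodonium ion on the β face and gives the trans-diaxial iodo acetate F6. Silver-assisted participation of the 4-acetate and acetate opening at C3 then give the 3β,4α-diacetate F7. Selective methanolysis of the secondary 3-acetate (K2CO3, MeOH, 0 °C) gives 28.

Further compounds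
F1 | step 14 | (1S,2S,5R)-2-Ar-7-oxobicyclo[3.2.1]octane-1-carbonyl chloride | C1C(=O)[C@]2(C(=O)Cl)C[C@H]1CC[C@H]2c1ccc(O[Si](C(C)C)(C(C)C)C(C)C)c(C)c1CO[Si](C(C)C)(C(C)C)C(C)C
F2 | step 14 | diazoketone, (1S,2S,5R)-2-Ar-1-(diazoacetyl)bicyclo[3.2.1]octan-7-one | C1C(=O)[C@]2(C(=O)C=[N+]=[N-])C[C@H]1CC[C@H]2c1ccc(O[Si](C(C)C)(C(C)C)C(C)C)c(C)c1CO[Si](C(C)C)(C(C)C)C(C)C
F3 | step 14 | spiro[4.5]dienone diketone (C7 ketone bonded to C20H2, no lactone oxygen) | C1C(=O)[C@]23C[C@H]1CC[C@H]2[C@@]1(C=CC(=O)C(C)=C1CO[Si](C(C)C)(C(C)C)C(C)C)CC3=O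
F4 | step 7 | (2E)-3-Ar-prop-2-en-1-ol | OC/C=C/c1ccc(O[Si](C(C)C)(C(C)C)C(C)C)c(C)c1CO[Si](C(C)C)(C(C)C)C(C)C
F5 | step 7 | (2E)-3-Ar-prop-2-en-1-yl methyl carbonate | COC(=O)OC/C=C/c1ccc(O[Si](C(C)C)(C(C)C)C(C)C)c(C)c1CO[Si](C(C)C)(C(C)C)C(C)C
F6 | step 19 | 3β-iodo-4α-acetoxy compound | C1C(=O)[C@]23C[C@H]1CC[C@H]2[C@@]1(CC[C@H](I)[C@@](C)(OC(C)=O)[C@H]1CO[Si](C(C)C)(C(C)C)C(C)C)COC3=O
F7 | step 19 | 3β,4α-diacetate | C1C(=O)[C@]23C[C@H]1CC[C@H]2[C@@]1(CC[C@H](OC(C)=O)[C@@](C)(OC(C)=O)[C@H]1CO[Si](C(C)C)(C(C)C)C(C)C)COC3=O
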